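**Retrosynthetic overview**
1. Alternaric acid ⇒ its methyl ester ⇒ cut of the skipped diene between the 1,1-disubstituted and the (E)-olefin: ruthenium-catalysed alkene–alkyne coupling of a 2-allyl-2,3-dihydroxy ester with a 3-(pent-4-ynoyl)dihydropyranone.
2. Quaternary carbinol C2 (the C2–allyl bond) ⇒ key step: chelate-controlled ester-enolate [2,3]-Wittig rearrangement of the O2-allyl ether of a 2,3-dihydroxy-4-methylhexanoate, with C3 directing C2.
3. C3/C4 ⇒ (Z)-crotylboration of (S)-glyceraldehyde acetonide made from (R)-solketal, then hydrogenation and oxidation of C1; the solketal centre directs C3/C4 and is itself re-set in the Wittig step.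
4. Acylpyranone ⇒ DCC/DMAP C-acylation of (R)-4-hydroxy-6-methyl-5,6-dihydropyran-2-one with pent-4-ynoic acid; pyranone ⇒ methyl (R)-3-hydroxybutanoate and tert-butyl acetate.
5. Ring order: the only ring, the dihydropyranone, is closed first (side branch, lactonisation), before acylation and fragment union.

Assumption: operations run in one flask without isolating the intermediate count as one step, and reagents named without a number are bought.

**Route**

Step 1
Reactants: 1 (R)-solketal
Product: 3 (1R,2S)-1-[(4S)-2,2-dimethyl-1,3-dioxolan-4-yl]-2-methylbut-3-en-1-ol, via (S)-glyceraldehyde acetonide 2 (not isolated)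
Conditions: TEMPO (0.1 equiv), PhI(OAc)2 (1.1 equiv), CH2Cl2, 0 °C to rt; then (Z)-crotylboronic acid pinacol ester (1.2 equiv), rt, 36 h; H2O work-up
Reagents that add atoms: (Z)-crotylboronic acid pinacol ester, C/C=C\CB1OC(C)(C)C(C)(C)O1
Why: TEMPO/PhI(OAc)2 oxidation gives the aldehyde, which is crotylborated at once through a closed six-membered chair transition state, the (Z)-boronate fixing the syn methyl/hydroxyl pair and Felkin–Anh (Cornforth) addition anti to the dioxolane C–O bond of the bought centre fixing the absolute sense, so the carbinol is (R) and the methyl-bearing carbon (S).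

Step 2
Reactants: 3 (1R,2S)-1-[(4S)-2,2-dimethyl-1,3-dioxolan-4-yl]-2-methylbut-3-en-1-ol
Product: 5 (2S,3R,4S)-4-methylhexane-1,2,3-triol, via saturated acetonide 4 (not isolated)
Conditions: H2 (1 atm), 10% Pd/C, MeOH, rt; filter; then 1 M aq. HCl (0.1 equiv), 40 °C; evaporate
Reagents that add atoms: none
Why: Catalytic hydrogenation turns the vinyl group into the ethyl arm of the sec-butyl unit and acid-catalysed acetal hydrolysis then frees the triol, with no stereocentre involved.

Step 3
Reactants: 5 (2S,3R,4S)-4-methylhexane-1,2,3-triol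
Product: 7 methyl (2R,3R,4S)-2,3-dihydroxy-4-methylhexanoate, via dihydroxy acid 6 (not isolated)
Conditions: TEMPO (5 mol %), NaBr (10 mol %), NaOCl (2.2 equiv), H2O, pH 10 (NaOH), 0 °C; HCl to pH 2, evaporate; then MeOH, HCl (cat.), 50 °C
Reagents that add atoms: water, O; methanol, CO
Why: Anelli-type TEMPO/hypochlorite oxidation takes only the primary alcohol through the aldehyde hydrate to the acid and Fischer esterification gives the methyl ester, while any epimerisation at C2 is harmless because that centre is made planar and re-set in step 5.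

Step 4
Reactants: 7 methyl (2R,3R,4S)-2,3-dihydroxy-4-methylhexanoate
Product: 9 methyl (2R,3R,4S)-3-hydroxy-4-methyl-2-(prop-2-en-1-yloxy)hexanoate, via stannylene acetal 8 (not isolated)
Conditions: Bu2SnO (1.05 equiv), toluene, reflux (Dean–Stark); then allyl bromide (1.5 equiv), CsF (1.5 equiv), DMF, rt
Reagents that add atoms: allyl bromide, C=CCBr; dibutyltin oxide, CCCC[Sn](=O)CCCC (carried in 8 only)
Why: Regioselective O-alkylation through the dibutylstannylene acetal, in which the fluoride-activated tin acetal reacts at the more acidic and less hindered oxygen next to the ester, so the allyl group goes to O2 and the hindered C3 hydroxyl stays free.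

Step 5
Reactants: 9 methyl (2R,3R,4S)-3-hydroxy-4-methyl-2-(prop-2-en-1-yloxy)hexanoate
Product: 10 methyl (2S,3R,4S)-2,3-dihydroxy-4-methyl-2-(prop-2-en-1-yl)hexanoate
Conditions: LiN(iPr)2 (2.5 equiv), THF, −78 to −20 °C, 3 h; aq. NH4Cl
Reagents that add atoms: none
Why: Ester-enolate [2,3]-Wittig rearrangement (a [2,3]-sigmatropic shift) of the dianion moves the allyl group from O2 to C2 through a five-membered envelope transition state, and because the C3 lithium alkoxide chelates the enolate oxygen in a six-membered ring (Fráter–Seebach-type control) the new C–C bond forms on the face away from the sec-butyl group, giving the (2S) quaternary carbinol.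

Step 6
Reactants: 11 methyl (3R)-3-hydroxybutanoate
Product: 12 tert-butyl (5R)-5-hydroxy-3-oxohexanoate
Conditions: tert-butyl acetate (3.6 equiv), LiN(iPr)2 (3.6 equiv), THF, −78 °C; then 11, −78 to −25 °C; aq. HCl to pH 5
Reagents that add atoms: tert-butyl acetate, CC(=O)OC(C)(C)C
Why: Crossed Claisen condensation in which excess lithium enolate first deprotonates the hydroxyl and then acylates on the methyl ester, the product being stored as its β-keto ester enolate so that no second addition occurs and the bought (R) centre is untouched.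

Step 7
Reactants: 12 tert-butyl (5R)-5-hydroxy-3-oxohexanoate
Product: 14 (6R)-4-hydroxy-6-methyl-5,6-dihydro-2H-pyran-2-one, via keto acid 13 (not isolated)
Conditions: CF3CO2H, CH2Cl2, rt, 3 h
Reagents that add atoms: none
Why: Acidolysis of the tert-butyl ester with loss of isobutene and spontaneous lactonisation of the δ-hydroxy β-keto acid close the six-membered ring, which rests as the enol.

Step 8
Reactants: 14 (6R)-4-hydroxy-6-methyl-5,6-dihydro-2H-pyran-2-one; 15 pent-4-ynoic acid
Product: 17 (6R)-4-hydroxy-6-methyl-3-(pent-4-ynoyl)-5,6-dihydro-2H-pyran-2-one, via enol ester 16 (not isolated)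
Conditions: DCC (1.1 equiv), DMAP (1.2 equiv), CH2Cl2, 0 °C to rt, 24 h
Reagents that add atoms: none
Why: Steglich O-acylation of the enol followed by DMAP-mediated O-to-C acyl migration (Fries-type rearrangement) gives the C3-acylated, internally hydrogen-bonded tricarbonyl as the thermodynamic product.

Step 9
Reactants: 10 methyl (2S,3R,4S)-2,3-dihydroxy-4-methyl-2-(prop-2-en-1-yl)hexanoate; 17 (6R)-4-hydroxy-6-methyl-3-(pent-4-ynoyl)-5,6-dihydro-2H-pyran-2-one
Product: 18 methyl alternarate
Conditions: [CpRu(MeCN)3]PF6 (10 mol %), acetone, rt, 4 h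
Reagents that add atoms: none
Why: Trost ruthenium-catalysed alkene–alkyne coupling (Alder-ene-type reaction) in which oxidative cyclisation to a ruthenacyclopentene, β-hydride elimination of an allylic hydrogen and reductive elimination join the terminal alkene carbon of 10 to the internal alkyne carbon of 17, giving the branched 1,4-diene with the new (E)-olefin, all atoms of both partners being kept and no stereocentre being touched.

Step 10
Reactants: 18 methyl alternarate
Product: 19 alternaric acid
Conditions: LiOH (4 equiv), THF–H2O 3:1, 0 °C to rt; then 1 M HCl to pH 2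
Reagents that add atoms: lithium hydroxide, [Li+].[OH-]
Why: Saponification of the α-hydroxy methyl ester, during which the acylpyranone is shielded from hydroxide as its delocalised tricarbonyl enolate, followed by acidification to the natural product.

**Compound list**
1 | (R)-solketal, [(4R)-2,2-dimethyl-1,3-dioxolan-4-yl]methanol | CC1(C)OC[C@H](O1)CO | starting material
2 | (S)-glyceraldehyde acetonide, (4S)-2,2-dimethyl-1,3-dioxolane-4-carbaldehyde | CC1(C)OC[C@H](O1)C=O | intermediate
3 | (1R,2S)-1-[(4S)-2,2-dimethyl-1,3-dioxolan-4-yl]-2-methylbut-3-en-1-ol | CC1(C)OC[C@H](O1)[C@H](O)[C@@H](C)C=C | intermediate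
4 | (1R,2S)-1-[(4S)-2,2-dimethyl-1,3-dioxolan-4-yl]-2-methylbutan-1-ol | CC1(C)OC[C@H](O1)[C@H](O)[C@@H](C)CC | intermediate
5 | (2S,3R,4S)-4-methylhexane-1,2,3-triol | OC[C@H](O)[C@H](O)[C@@H](C)CC | intermediate
6 | (2R,3R,4S)-2,3-dihydroxy-4-methylhexanoic acid | OC(=O)[C@H](O)[C@H](O)[C@@H](C)CC | intermediate
7 | methyl (2R,3R,4S)-2,3-dihydroxy-4-methylhexanoate | COC(=O)[C@H](O)[C@H](O)[C@@H](C)CC | intermediate
8 | methyl (4R,5R)-2,2-dibutyl-5-[(2S)-butan-2-yl]-1,3,2-dioxastannolane-4-carboxylate | COC(=O)[C@H](O[Sn]1(CCCC)CCCC)[C@H](O1)[C@@H](C)CC | intermediate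
9 | methyl (2R,3R,4S)-3-hydroxy-4-methyl-2-(prop-2-en-1-yloxy)hexanoate | COC(=O)[C@H](OCC=C)[C@H](O)[C@@H](C)CC | intermediate
10 | methyl (2S,3R,4S)-2,3-dihydroxy-4-methyl-2-(prop-2-en-1-yl)hexanoate | C=CC[C@@](O)(C(=O)OC)[C@H](O)[C@@H](C)CC | intermediate
11 | methyl (3R)-3-hydroxybutanoate | C[C@@H](O)CC(=O)OC | starting material
12 | tert-butyl (5R)-5-hydroxy-3-oxohexanoate | C[C@@H](O)CC(=O)CC(=O)OC(C)(C)C | intermediate
13 | (5R)-5-hydroxy-3-oxohexanoic acid | C[C@@H](O)CC(=O)CC(=O)O | intermediate
14 | (6R)-4-hydroxy-6-methyl-5,6-dihydro-2H-pyran-2-one | C[C@@H]1CC(O)=CC(=O)O1 | intermediate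
15 | pent-4-ynoic acid | C#CCCC(=O)O | starting material
16 | (2R)-2-methyl-6-oxo-3,6-dihydro-2H-pyran-4-yl pent-4-ynoate | C[C@@H]1CC(OC(=O)CCC#C)=CC(=O)O1 | intermediate
17 | (6R)-4-hydroxy-6-methyl-3-(pent-4-ynoyl)-5,6-dihydro-2H-pyran-2-one | C[C@@H]1CC(O)=C(C(=O)CCC#C)C(=O)O1 | intermediate
18 | methyl alternarate, methyl (2S,3E)-2-hydroxy-2-[(1R,2S)-1-hydroxy-2-methylbutyl]-9-[(6R)-4-hydroxy-6-methyl-2-oxo-5,6-dihydro-2H-pyran-3-yl]-6-methylidene-9-oxonon-3-enoate | C=C(C/C=C/[C@@](O)(C(=O)OC)[C@H](O)[C@@H](C)CC)CCC(=O)C1=C(O)C[C@@H](C)OC1=O | intermediate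
19 | alternaric acid | C=C(C/C=C/[C@@](O)(C(=O)O)[C@H](O)[C@@H](C)CC)CCC(=O)C1=C(O)C[C@@H](C)OC1=O | target

**Count and risks**

Total steps: 10. Longest linear sequence: 7 (steps 1, 2, 3, 4, 5, 9, 10).

Step 5 (ester-enolate [2,3]-Wittig rearrangement). The tertiary α-hydrogen may be removed slowly, a [1,2]-shift or retro-aldol cleavage may compete, and the facial control rests on the chelate holding. The fallback sets out from 7 and comes back at 10. O2 of 7 is protected through the tin acetal (Bu2SnO, then MeOCH2Cl and CsF) to give the methoxymethyl ether F5. Its dianion (LiN(iPr)2, 2.2 equiv, THF, −78 to −20 °C) is C-allylated with allyl bromide in an intermolecular Fráter–Seebach alkylation, anti to the sec-butyl group, to give the allylated ester F6. HCl in MeOH removes the acetal and gives 10.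

Step 4 (regioselective O-allylation). Some allylation at O3 or at both oxygens would cost material and need separation. The fallback sets out from 5 and comes back at 9. Triol 5 with 4-methoxybenzaldehyde dimethyl acetal and camphorsulfonic acid gives the thermodynamic six-membered acetal F1, in which only O2 is free. NaH and allyl bromide give the allyl ether F2. 80% aq. AcOH releases the diol F3. TEMPO/PhI(OAc)2 in MeCN–H2O oxidises the primary alcohol to the acid F4, and MeOH with catalytic HCl gives 9.

Step 9 (ruthenium-catalysed coupling). The acidic, chelating acylpyranone may slow the cationic ruthenium catalyst or erode the branched/linear ratio. The fallback sets out from 15 and comes back at 18. Acid 15 is esterified with 9-fluorenylmethanol (DCC, DMAP) to the fluorenylmethyl ester F7. F7 is coupled with 10 under the same [CpRu(MeCN)3]PF6 catalysis to the diene diester F8. Et3N releases the acid F9, and F9 acylates 14 (DCC, DMAP, O-to-C migration) to rejoin the route at 18.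

Further compounds
F1 | step 4 | (2S,4R,5S)-4-[(2S)-butan-2-yl]-2-(4-methoxyphenyl)-1,3-dioxan-5-ol | COc1ccc(cc1)[C@H]2OC[C@H](O)[C@H](O2)[C@@H](C)CC
F2 | step 4 | (2S,4R,5S)-4-[(2S)-butan-2-yl]-2-(4-methoxyphenyl)-5-(prop-2-en-1-yloxy)-1,3-dioxane | COc1ccc(cc1)[C@H]2OC[C@H](OCC=C)[C@H](O2)[C@@H](C)CC
F3 | step 4 | (2S,3R,4S)-4-methyl-2-(prop-2-en-1-yloxy)hexane-1,3-diol | OC[C@H](OCC=C)[C@H](O)[C@@H](C)CC
F4 | step 4 | (2R,3R,4S)-3-hydroxy-4-methyl-2-(prop-2-en-1-yloxy)hexanoic acid | OC(=O)[C@H](OCC=C)[C@H](O)[C@@H](C)CC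
F5 | step 5 | methyl (2R,3R,4S)-3-hydroxy-2-(methoxymethoxy)-4-methylhexanoate | COC(=O)[C@H](OCOC)[C@H](O)[C@@H](C)CC
F6 | step 5 | methyl (2S,3R,4S)-3-hydroxy-2-(methoxymethoxy)-4-methyl-2-(prop-2-en-1-yl)hexanoate | C=CC[C@@](OCOC)(C(=O)OC)[C@H](O)[C@@H](C)CC
F7 | step 9 | (9H-fluoren-9-yl)methyl pent-4-ynoate | C#CCCC(=O)OCC1c2ccccc2-c2ccccc12
F8 | step 9 | 9-[(9H-fluoren-9-yl)methyl] 1-methyl (2S,3E)-2-hydroxy-2-[(1R,2S)-1-hydroxy-2-methylbutyl]-6-methylidenenon-3-enedioate | C=C(C/C=C/[C@@](O)(C(=O)OC)[C@H](O)[C@@H](C)CC)CCC(=O)OCC1c2ccccc2-c2ccccc12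
F9 | step 9 | (6E,8S)-8-hydroxy-8-[(1R,2S)-1-hydroxy-2-methylbutyl]-9-methoxy-4-methylidene-9-oxonon-6-enoic acid | C=C(C/C=C/[C@@](O)(C(=O)OC)[C@H](O)[C@@H](C)CC)CCC(=O)O
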